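The easy step is to read the end of the violet run: J reads 15.1% at 90.0 min and 14.6% at 150 min, a difference the size of the scatter of 0.5 percentage points, so within that scatter J has stopped rising, while E reads 38.9%. Two chemists read this stall differently.

| setting | violet | blue | flask |
|---|---|---|---|
| E | 26 mM | 26 mM | 26 mM |
| G | 26 mM | 26 mM | 26 mM |
| X | 52 mM | 52 mM | 52.0 mM |
| L | 1.3 mM | 1.3 mM | 1.3 mM |
| temperature | 5 °C | 0 °C | 5 °C |
| remark | the very flask that is asked about, followed so far | run made earlier |  |
| time |  |  | 4.0 h |

| run | time / min | J / % | E / % |
|---|---|---|---|
| violet | 12.0 | 10.4 | 41.9 |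
| violet | 40.0 | 13.3 | 39.7 |
| violet | 60.0 | 13.8 | 40.2 |
| violet | 90.0 | 15.1 | 38.8 |
| violet | 150 | 14.6 | 38.9 |
| blue | 12.0 | 8.2 | 42.5 |
| blue | 40.0 | 13.9 | 39.5 |
| blue | 60.0 | 14.7 | 38.5 |
| blue | 90.0 | 16.0 | 39.1 |
| blue | 150 | 16.0 | 38.4 |

(standard deviation of a reading: 0.5 percentage points)

* J, in percent of the E and G together first charged, at 4.0 h
* what to do for the largest gain in J; "none" if nothing gains more than 2 percentage points (alder / cedar / oak / elm / maple / none)
* J present, with what was taken out counted in, in percent of the E and G together first charged, after oak
* J present, with what was taken out counted in, in percent of the E and G together first charged, after elm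

- alder: change nothing and wait 2.0 h more
- cedar: at 4.0 h add L, 50.0% of the amount charged, then wait 2.0 h
- oak: at 4.0 h raise the temperature by 20 K, then wait 2.0 h
- elm: at 4.0 h add X, 50.0% of the amount charged, then wait 2.0 h
- maple: at 4.0 h take out 90% of the J then present, then wait 2.0 h

- L is single-handed; E and G are mirror images of each other, charged as a racemate, each of them at the stated concentration
- J taken out counts as made
- steps under discussion: X + L + G -> L + D; E <-> G; X + L + E -> L + J; X -> Z; 2 X -> Q
- additions bring no volume worth counting

The first chemist holds that the violet flask stopped for want of X, so she writes the balance of X. The amount of X charged, 52.0 mM, equals E and G together, so a percent of J is also a percent of the X charged. From the last two violet readings she gets 14.8%. This is the return of X, the J made per X charged. She expects J to stay there at 4.0 h, and after oak too, since heat brings no new X. For elm, with the added X at the same return, her reckoning puts J at 22.3%.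

The second chemist holds that L dies during the run, with X still waiting. On that view, J per L is the fixed number, and cedar, not elm, restarts the flask. For the addition of 50.0% of L, her reckoning puts J at 22.3%.

The forecast takes the first side, with 15.2% at 4.0 h, 15.4% after oak, 21.3% after elm and the choice elm, lower on elm than the first chemist's figure, on the grounds that “Fresh X restarts the reaction”.

The simulation gives 14.9% at 4.0 h, 14.9% after oak and 23.8% after elm, and the choice is elm, with a gain of 8.9 points against 0 points for cedar. At 240 min the violet flask holds L at 100% and X at 0%, so X is the limiting reagent and the first chemist wins.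

    X + L + G → L + D (k = 4.10 /M²/s, Ea = 47.0 kJ/mol)
    E ⇌ G (k = 9.70 × 10⁻⁴ /s, Ea = 75.0 kJ/mol)
    X + L + E → L + J (k = 9.80 /M²/s, Ea = 43.0 kJ/mol)
    X → Z (k = 3.30 × 10⁻⁴ /s, Ea = 80.0 kJ/mol)
    2 X → Q (k = 0.0320 /M/s, Ea = 56.0 kJ/mol)
    (constants at 5 °C)

J stops in the violet flask because the level of X falls: with that level held, J reaches 67.0% at 4.0 h, against 14.9%. The path in which two X give Q is a part of this, since without it J reaches 34.7%. Reckoned on the simulated values, the X added in elm returned 17.7%, more than the 14.9% of the first charge.

The second chemist's J per L has its region in L charged at the start, where J moves with L. For the neighbour flask with 0.52 mM of L, the return scaled in proportion to L gives 5.94% of J. The computed neighbour flask holds 7.57% of J at 4.0 h, above that figure.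

The data come from a simulation on assumed constants, and the scatter is random.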